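Ring A is the resorcinol ring (a1–a6; a4 is the biaryl carbon, a5 bears C7). Ring B is the fused catechol (b1–b6), ring C the pendant catechol, ring D the monophenol ring (d1 bears C10, d5 is the biaryl carbon, d6 bears C8). C7/C8 are the CH2/CH of the six-membered ring, C9 is the CH bearing ring C, and C10 is the CH2 of the seven-membered ring.
The strategy rests on ring B: its oxygens sit on the neighbours b3/b4, its only carbon substituents (C8, C9) on the neighbours b1/b6, and b2/b5 carry hydrogen. Ring B is therefore the [2+2+2] sum of an ethynyl group on C8 (b1≡b2), an ethynyl group on C9 (b6≡b5) and a symmetric alkyne b3≡b4 whose two boryl groups are latent hydroxyls.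
The key disconnection cuts b1–b6, b2–b3 and b4–b5, the last C–C bonds made. It leads back to the C8,C9-diethynyl dihydrophenanthrene pentamethyl ether and bis(pinacolatoboryl)acetylene; C–B to C–O oxidation and demethylation follow.
The diyne comes from the matching dialdehyde by a double Corey–Fuchs sequence. The six-membered ring comes from a4–d5 direct arylation of an open aryl bromide at the silyl ether stage. C8 and C9 come from two Evans alkylations (C7–C8, then C9–C10) with (S)-4-benzyloxazolidin-2-one.
Rings A, C and D are bought; the six-membered carbocycle closes in step 12, and ring B and the seven-membered ring close together in step 18.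

Key step: step 18

Design remark: d6 is flanked on both sides, and an arylmetal there cannot coexist with a propargylic halide, so C8 is carried on ring D from the start as an arylacetic acid carbon. The alkynes are installed only after the palladium ring closure, because an arylpalladium at a4 would add 5-exo-dig to an alkyne on C8.
Assumption: the chelated Z-enolate model (attack anti to the auxiliary benzyl group) is taken to hold for both arylacetyl imides. From steps 6 and 9 on, the spatial arrangement at C8 and C9 stays constant; the CIP letters change only because substituent priorities change.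

Step 1
Reactants: 1 2-bromo-5-methoxybenzyl alcohol
Product: 2 [(2-bromo-5-methoxybenzyl)oxy](tert-butyl)dimethylsilane
Conditions: TBSCl, imidazole, DMF, 0 °C to rt
Reagents that add atoms: tert-butyldimethylsilyl chloride, CC(C)(C)[Si](C)(C)Cl
Why: Silyl ether protection masks the C10 hydroxyl, the later leaving-group site on d1, against the zinc enolate, hydroxide and amide base of steps 2 to 6.

Step 2
Reactants: 2 silyl ether; 3 (2-ethoxy-2-oxoethyl)zinc bromide (commercial solution)
Product: 4 ethyl {2-[(tert-butyldimethylsilyloxy)methyl]-4-methoxyphenyl}acetate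
Conditions: Pd2(dba)3 (2.5 mol%), XPhos (10 mol%), THF, 65 °C
Reagents that add atoms: none
Why: Negishi-type coupling of a Reformatsky reagent (palladium-catalysed α-arylation of a zinc ester enolate) replaces the d6 bromide by the CH2CO2Et unit that holds C8 and the future b1 carbon, and the nearly neutral zinc enolate leaves the silyl ether alone.

Step 3
Reactants: 4 ethyl ester
Product: 5 {2-[(tert-butyldimethylsilyloxy)methyl]-4-methoxyphenyl}acetic acid
Conditions: LiOH, THF/EtOH/H2O, rt; then 1 M HCl to pH 4, 0 °C
Reagents that add atoms: lithium hydroxide, [Li+].[OH-]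
Why: Saponification of the unhindered ester frees the acid for auxiliary attachment, and the primary TBS ether tolerates hydroxide and brief mild acidification.

Step 4
Reactants: 5 acid; 6 (S)-4-benzyloxazolidin-2-one
Product: 7 (4S)-4-benzyl-3-({2-[(tert-butyldimethylsilyloxy)methyl]-4-methoxyphenyl}acetyl)oxazolidin-2-one
Conditions: DCC, DMAP (cat.), CH2Cl2, 0 °C to rt
Reagents that add atoms: none
Why: Steglich-type carbodiimide/DMAP N-acylation attaches the Evans auxiliary to the arylacetic acid without strong base.

Step 5
Reactants: 8 3,5-dimethoxybenzyl bromide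
Product: 9 2-bromo-3,5-dimethoxybenzyl bromide
Conditions: NBS (1.0 equiv), MeCN, 0 °C, dark
Reagents that add atoms: N-bromosuccinimide, O=C1CCC(=O)N1Br
Why: Electrophilic aromatic bromination of the resorcinol dimethyl ether ring goes to C2 (para to one methoxy group, ortho to the other), which is preferred over C4 between the two methoxy groups, and this installs the a4 halide needed in step 12.

Step 6
Reactants: 7 ring D imide; 9 ring A benzylic bromide
Product: 11 (4S)-4-benzyl-3-[(2S)-3-(2-bromo-3,5-dimethoxyphenyl)-2-{2-[(tert-butyldimethylsilyloxy)methyl]-4-methoxyphenyl}propanoyl]oxazolidin-2-one, via sodium Z-enolate 10 (not isolated)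
Conditions: NaHMDS (1.05 equiv), THF, −78 °C; then 9, −78 to −20 °C
Reagents that add atoms: none
Why: Evans asymmetric alkylation, in which the chelated sodium Z-enolate is attacked by the benzylic bromide on the face opposite the auxiliary benzyl group; this forms C7–C8 and sets C8 (S in the imide), and the minor diastereomer should be removable by chromatography.

Step 7
Reactants: 11 C8 imide
Product: 12 (4S)-4-benzyl-3-[(2S)-3-(2-bromo-3,5-dimethoxyphenyl)-2-[2-(bromomethyl)-4-methoxyphenyl]propanoyl]oxazolidin-2-one
Conditions: Ph3PBr2, CH2Cl2, 0 °C to rt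
Reagents that add atoms: dibromotriphenylphosphorane, BrP(Br)(c1ccccc1)(c1ccccc1)c1ccccc1
Why: Appel-type activation of the silyl ether oxygen as an alkoxyphosphonium ion, followed by SN2 attack of bromide, turns the benzylic OTBS directly into the C10 bromide under neutral conditions that touch neither the imide nor C8.

Step 8
Reactants: 13 (3,4-dimethoxyphenyl)acetic acid; 6 (S)-4-benzyloxazolidin-2-one
Product: 14 (4S)-4-benzyl-3-[(3,4-dimethoxyphenyl)acetyl]oxazolidin-2-one
Conditions: DCC, DMAP (cat.), CH2Cl2, 0 °C to rt
Reagents that add atoms: none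
Why: The same Steglich-type N-acylation loads the ring C arylacetic acid onto the Evans auxiliary.

Step 9
Reactants: 14 ring C imide; 12 ring D benzylic bromide
Product: 16 (4S)-4-benzyl-3-[(2S)-3-{2-[(2S)-1-[(4S)-4-benzyl-2-oxooxazolidin-3-yl]-3-(2-bromo-3,5-dimethoxyphenyl)-1-oxopropan-2-yl]-5-methoxyphenyl}-2-(3,4-dimethoxyphenyl)propanoyl]oxazolidin-2-one, via sodium Z-enolate 15 (not isolated)
Conditions: NaHMDS, THF, −78 °C; then 12, −78 to −20 °C
Reagents that add atoms: none
Why: This second Evans alkylation keeps the enolate on the separate ring C fragment, so that no enolate shares a molecule with an imide carbonyl (no Dieckmann closure); attack anti to the auxiliary benzyl group forms C9–C10 and sets C9 (S in the imide), and allylic strain shields the tertiary C8–H from deprotonation.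

Step 10
Reactants: 16 bis-imide
Product: 17 (2S)-3-(2-bromo-3,5-dimethoxyphenyl)-2-{2-[(2S)-2-(3,4-dimethoxyphenyl)-3-hydroxypropyl]-4-methoxyphenyl}propan-1-ol
Conditions: LiBH4, H2O (2 equiv), Et2O/THF, 0 °C
Reagents that add atoms: none
Why: Reductive cleavage of both Evans auxiliaries with borohydride gives the two primary alcohols, spares the aryl bromide, and passes through no enolizable intermediate that could erode C8 or C9.

Step 11
Reactants: 17 diol
Product: 18 bis(tert-butyldimethylsilyl) ether of 17 (C8 S, C9 S)
Conditions: TBSCl, imidazole, DMF, rt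
Reagents that add atoms: tert-butyldimethylsilyl chloride, CC(C)(C)[Si](C)(C)Cl
Why: Silylation keeps the primary alcohols from being oxidized or O-arylated by the arylpalladium intermediate of step 12.

Step 12
Reactants: 18 open aryl bromide
Product: 19 (10S)-10-[(tert-butyldimethylsilyloxy)methyl]-1-[(2S)-3-(tert-butyldimethylsilyloxy)-2-(3,4-dimethoxyphenyl)propyl]-3,5,7-trimethoxy-9,10-dihydrophenanthrene
Conditions: Pd(OAc)2 (10 mol%), PCy3·HBF4 (20 mol%), PivOH (30 mol%), K2CO3, DMA, 120 °C
Reagents that add atoms: none
Why: Intramolecular palladium-catalysed direct arylation (oxidative addition at a4–Br, pivalate-assisted concerted metalation–deprotonation at d5, reductive elimination) closes the six-membered ring; d5 is the only free position ortho to d6, so only one ring can form, and neither stereocentre bears an acidic hydrogen at this stage.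

Step 13
Reactants: 19 tricyclic bis-silyl ether
Product: 20 [(10S)-1-[(2S)-2-(3,4-dimethoxyphenyl)-3-hydroxypropyl]-3,5,7-trimethoxy-9,10-dihydrophenanthren-10-yl]methanol
Conditions: TBAF, THF, rt
Reagents that add atoms: none
Why: Fluoride-induced desilylation frees both primary alcohols without affecting any other group.

Step 14
Reactants: 20 diol
Product: 21 (10S)-1-[(2S)-2-(3,4-dimethoxyphenyl)-3-oxopropyl]-3,5,7-trimethoxy-9,10-dihydrophenanthrene-10-carbaldehyde
Conditions: Dess–Martin periodinane, NaHCO3, CH2Cl2, 0 °C, argon; used crude at once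
Reagents that add atoms: none
Why: Buffered Dess–Martin oxidation stops at the bis(α-aryl aldehyde) and exposes it to neither amine base nor strong acid, which keeps enolization at C8 and C9 to a minimum.

Step 15
Reactants: 21 dialdehyde
Product: 22 (10R)-10-(2,2-dibromoethenyl)-1-[(2R)-4,4-dibromo-2-(3,4-dimethoxyphenyl)but-3-en-1-yl]-3,5,7-trimethoxy-9,10-dihydrophenanthrene
Conditions: CBr4, PPh3, Zn dust, CH2Cl2, rt (ylide preformed); then 21, 0 °C
Reagents that add atoms: carbon tetrabromide, BrC(Br)(Br)Br
Why: Ramirez dibromoolefination, the first half of the Corey–Fuchs sequence, is a Wittig-type reaction run under essentially neutral conditions; it is chosen over carbonate/methanol diazophosphonate homologation to protect the α-aryl stereocentres, and it adds the b2 and b5 carbons.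

Step 16
Reactants: 22 bis(dibromoalkene)
Product: 24 (10R)-1-[(2R)-2-(3,4-dimethoxyphenyl)but-3-yn-1-yl]-10-ethynyl-3,5,7-trimethoxy-9,10-dihydrophenanthrene, via dilithium bis-acetylide 23 (not isolated)
Conditions: n-BuLi (4.4 equiv), THF, −78 °C; H2O quench at −78 °C
Reagents that add atoms: none
Why: In the second half of the Corey–Fuchs sequence, bromine–lithium exchange and a Fritsch–Buttenberg–Wiechell 1,2-shift give the lithium acetylides, and cold protonation releases both terminal alkynes before the propargylic C–H can be metalated.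

Step 17
Reactants: 25 trichloroethylene; 26 2-isopropoxy-4,4,5,5-tetramethyl-1,3,2-dioxaborolane
Product: 29 bis(pinacolatoboryl)acetylene, via dilithioacetylene 27 (not isolated), via dilithium bis-borate 28 (not isolated)
Conditions: n-BuLi (3 equiv), Et2O, −78 °C to rt; 26 (2 equiv), −78 °C to rt; HCl in Et2O (2 equiv)
Reagents that add atoms: none
Why: This is the standard alkynylboronate synthesis, in which dilithioacetylene (from deprotonation, chloride loss and chlorine–lithium exchange of trichloroethylene) adds to two alkoxyborolanes and anhydrous acid collapses the ate complexes by loss of isopropanol.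

Step 18
Reactants: 24 C8,C9-diethynyl precursor; 29 bis(pinacolatoboryl)acetylene
Product: 30 ring B b3,b4-bis(pinacol boronate) of the target pentamethyl ether (C8 R, C9 S)
Conditions: 29 (4 equiv), CpCo(CO)2 (20 mol%, two portions), degassed xylenes, reflux (about 140 °C), visible-light irradiation; 24 added by syringe pump over 10 h
Reagents that add atoms: none
Why: Loss of CO gives a monovalent CpCo fragment that binds both ethynyl groups of 24 and couples them oxidatively to a trivalent cobaltacyclopentadiene (bond b1–b6, cobalt on b2 and b5); 29 then coordinates and inserts, and reductive elimination forms b2–b3 and b4–b5 and returns the catalyst. The closest known reaction type is the cobalt-catalysed [2+2+2] cotrimerization of α,ω-diynes with bis(silyl)- or borylalkynes, which is documented for diborylacetylene and for benzo-tethered diynes that close seven-membered rings. The seven-membered ring (C8, b1, b6, C9, C10, d1, d6) closes in the oxidative coupling as the ring fused to the metallacycle, and ring B closes in the insertion/reductive-elimination event. No stereocentre is made, since C8 and C9 are spectators under neutral, base-free conditions (the C9 letter changes from R to S only because b6 outranks ring C). The step needs cross- over self-trimerization: 29 is too hindered to trimerize with itself and is used in excess, 24 is kept dilute by slow addition, and the ortho-phenylene unit d6–d1 in the five-atom tether together with the pseudo-axial ethynyl group on C8 (forced by peri strain with the d1 arm) holds the two alkynes close. There is no regiochemical question because 29 is symmetric.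

Step 19
Reactants: 30 bis-boronate
Product: 31 target pentamethyl ether with free ring B catechol (b3,b4-diol; C8 R, C9 S)
Conditions: NaBO3·4H2O, THF/H2O, rt; aqueous NH4Cl work-up
Reagents that add atoms: sodium perborate, [Na+].[O-]OB=O
Why: Oxidative C–B to C–O conversion (1,2-aryl shift from boron to peroxide oxygen) replaces each boryl group by hydroxyl at the same carbon, and mild perborate limits over-oxidation of the catechol.

Step 20
Reactants: 31 pentamethyl ether
Product: 32 CNP0306974.1 (C8 R, C9 S)
Conditions: BBr3 (12 equiv), CH2Cl2, −78 °C to rt; H2O quench, argon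
Reagents that add atoms: none
Why: Lewis acid aryl methyl ether cleavage with BBr3 removes all five methyl groups, and C8 and C9 carry neither a leaving group nor an acidic hydrogen, so the configuration is kept.

Compound list
1 | 2-bromo-5-methoxybenzyl alcohol | COc1ccc(Br)c(CO)c1 | starting material
2 | [(2-bromo-5-methoxybenzyl)oxy](tert-butyl)dimethylsilane | COc1ccc(Br)c(CO[Si](C)(C)C(C)(C)C)c1 | intermediate
3 | (2-ethoxy-2-oxoethyl)zinc bromide | CCOC(=O)C[Zn]Br | starting material
4 | ethyl {2-[(TBS-oxy)methyl]-4-methoxyphenyl}acetate | CCOC(=O)Cc1ccc(OC)cc1CO[Si](C)(C)C(C)(C)C | intermediate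
5 | {2-[(TBS-oxy)methyl]-4-methoxyphenyl}acetic acid | COc1ccc(CC(=O)O)c(CO[Si](C)(C)C(C)(C)C)c1 | intermediate
6 | (S)-4-benzyloxazolidin-2-one | O=C1N[C@@H](Cc2ccccc2)CO1 | starting material
7 | ring D arylacetyl imide | COc1ccc(CC(=O)N2[C@@H](Cc3ccccc3)COC2=O)c(CO[Si](C)(C)C(C)(C)C)c1 | intermediate
8 | 3,5-dimethoxybenzyl bromide | COc1cc(CBr)cc(OC)c1 | starting material
9 | 2-bromo-3,5-dimethoxybenzyl bromide | COc1cc(CBr)c(Br)c(OC)c1 | intermediate
10 | sodium Z-enolate of 7 | [Na+].[O-]/C(=C\c1ccc(OC)cc1CO[Si](C)(C)C(C)(C)C)N1[C@@H](Cc2ccccc2)COC1=O | intermediate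
11 | C8-alkylated imide, OTBS (C8 S) | COc1cc(OC)c(Br)c(C[C@H](C(=O)N2[C@@H](Cc3ccccc3)COC2=O)c2ccc(OC)cc2CO[Si](C)(C)C(C)(C)C)c1 | intermediate
12 | C8-alkylated imide, C10 bromide (C8 S) | COc1cc(OC)c(Br)c(C[C@H](C(=O)N2[C@@H](Cc3ccccc3)COC2=O)c2ccc(OC)cc2CBr)c1 | intermediate
13 | (3,4-dimethoxyphenyl)acetic acid | COc1ccc(CC(=O)O)cc1OC | starting material
14 | ring C arylacetyl imide | COc1ccc(CC(=O)N2[C@@H](Cc3ccccc3)COC2=O)cc1OC | intermediate
15 | sodium Z-enolate of 14 | [Na+].[O-]/C(=C\c1ccc(OC)c(OC)c1)N1[C@@H](Cc2ccccc2)COC1=O | intermediate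
16 | bis-imide (C8 S, C9 S) | COc1cc(OC)c(Br)c(C[C@H](C(=O)N2[C@@H](Cc3ccccc3)COC2=O)c2ccc(OC)cc2C[C@H](C(=O)N2[C@@H](Cc3ccccc3)COC2=O)c2ccc(OC)c(OC)c2)c1 | intermediate
17 | open bromo diol (C8 S, C9 S) | COc1cc(OC)c(Br)c(C[C@H](CO)c2ccc(OC)cc2C[C@H](CO)c2ccc(OC)c(OC)c2)c1 | intermediate
18 | open bromo bis-TBS ether | COc1cc(OC)c(Br)c(C[C@H](CO[Si](C)(C)C(C)(C)C)c2ccc(OC)cc2C[C@H](CO[Si](C)(C)C(C)(C)C)c2ccc(OC)c(OC)c2)c1 | intermediate
19 | dihydrophenanthrene bis-TBS ether | COc1cc(OC)c2c(c1)C[C@H](CO[Si](C)(C)C(C)(C)C)c1c-2cc(OC)cc1C[C@H](CO[Si](C)(C)C(C)(C)C)c1ccc(OC)c(OC)c1 | intermediate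
20 | dihydrophenanthrene diol | COc1cc(OC)c2c(c1)C[C@H](CO)c1c-2cc(OC)cc1C[C@H](CO)c1ccc(OC)c(OC)c1 | intermediate
21 | dihydrophenanthrene dialdehyde (C8 S, C9 S) | COc1cc(OC)c2c(c1)C[C@H](C=O)c1c-2cc(OC)cc1C[C@H](C=O)c1ccc(OC)c(OC)c1 | intermediate
22 | bis(1,1-dibromoalkene) (C8 R, C9 R) | COc1cc(OC)c2c(c1)C[C@H](C=C(Br)Br)c1c-2cc(OC)cc1C[C@H](C=C(Br)Br)c1ccc(OC)c(OC)c1 | intermediate
23 | dilithium bis-acetylide | COc1cc(OC)c2c(c1)C[C@H](C#C[Li])c1c-2cc(OC)cc1C[C@H](C#C[Li])c1ccc(OC)c(OC)c1 | intermediate
24 | C8,C9-diethynyl precursor (C8 R, C9 R) | COc1cc(OC)c2c(c1)C[C@H](C#C)c1c-2cc(OC)cc1C[C@H](C#C)c1ccc(OC)c(OC)c1 | intermediate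
25 | trichloroethylene | ClC=C(Cl)Cl | starting material
26 | 2-isopropoxy-4,4,5,5-tetramethyl-1,3,2-dioxaborolane | CC(C)OB1OC(C)(C)C(C)(C)O1 | starting material
27 | dilithioacetylene | [Li]C#C[Li] | intermediate
28 | dilithium ethynediylbis[isopropoxy(pinacolato)borate] | [Li+].[Li+].CC(C)O[B-]1(OC(C)(C)C(C)(C)O1)C#C[B-]1(OC(C)C)OC(C)(C)C(C)(C)O1 | intermediate
29 | bis(pinacolatoboryl)acetylene | CC1(C)OB(C#CB2OC(C)(C)C(C)(C)O2)OC1(C)C | intermediate
30 | ring B bis(pinacol boronate) of the pentamethyl ether (C8 R, C9 S) | COc1cc(OC)c2c(c1)C[C@@H]1c3cc(B4OC(C)(C)C(C)(C)O4)c(B4OC(C)(C)C(C)(C)O4)cc3[C@H](c3ccc(OC)c(OC)c3)Cc3cc(OC)cc-2c31 | intermediate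
31 | pentamethyl ether with free ring B catechol | COc1cc(OC)c2c(c1)C[C@@H]1c3cc(O)c(O)cc3[C@H](c3ccc(OC)c(OC)c3)Cc3cc(OC)cc-2c31 | intermediate
32 | CNP0306974.1 | Oc1cc(O)c2c(c1)C[C@@H]1c3cc(O)c(O)cc3[C@H](c3ccc(O)c(O)c3)Cc3cc(O)cc-2c31 | target

Total step count: 20. Longest linear sequence: 17 steps (1–4, 6, 7, 9–16, 18–20).

Steps most likely to fail
1. Step 18. The oxidative coupling that closes the seven-membered ring is slow, so the terminal diyne may oligomerize or trimerize with itself. Insertion of the very hindered diborylalkyne into the crowded cobaltacycle may also lag. The fallback sets out from 24 and comes back at 31. Diyne 24 is cotrimerized under the same cobalt catalysis and slow addition with the small, commercial 2-ethynyl-4,4,5,5-tetramethyl-1,3,2-dioxaborolane, which should insert far more readily. This should give the two regioisomeric monoboronates, the b3-boronate F1 and the b4-boronate F2, which need not be separated. NaBO3 oxidation converts them into the b3-phenol F3 and the b4-phenol F4. Ortho-oxygenation of these phenols with IBX in DMF at rt attacks the unhindered ortho position (b4 in F3, b3 in F4). Both isomers are thereby funnelled into the single ring B ortho-quinone F5, which is reduced in the same flask with Na2S2O4 to catechol 31.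
2. Step 15 (together with the handling of 21). The two α-aryl aldehydes may enolize, with erosion of configuration at C8 and C9, and the dihydrophenanthrene may be dehydrogenated by air during the olefination. The fallback sets out from 21 and comes back at 24, bypassing 22 and 23. Crude 21 is added at −78 °C to lithiated trimethylsilyldiazomethane (TMSCHN2, n-BuLi, THF) in a Colvin rearrangement. Carbonyl addition, Peterson-type loss of silanolate and loss of N2 give alkylidene carbenes, and their 1,2-hydrogen shift delivers both terminal alkynes in one cold operation, without phosphonium salts or zinc halide.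
3. Step 12. Oxidative addition of the di-ortho-substituted, electron-rich bromide may be sluggish, and hydrodebromination or desilylation may occur at 120 °C. The fallback sets out from 18 and comes back at 19. Copper-catalysed aromatic Finkelstein exchange (CuI, NaI, trans-N,N'-dimethylcyclohexane-1,2-diamine, dioxane, 110 °C) gives the aryl iodide F6. F6 is then cyclized photochemically (medium-pressure mercury lamp, MeCN, Et3N), the classical dehydrohalogenative photocyclization of 2-iodobibenzyls to 9,10-dihydrophenanthrenes. Homolysis of the carbon–iodine bond gives the a4 aryl radical, which attacks d5, and loss of hydrogen iodide rearomatizes to 19.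

Further compounds
F1 | step 18 | ring B b3-(pinacol boronate) of the pentamethyl ether | COc1cc(OC)c2c(c1)C[C@@H]1c3cc(B4OC(C)(C)C(C)(C)O4)ccc3[C@H](c3ccc(OC)c(OC)c3)Cc3cc(OC)cc-2c31
F2 | step 18 | ring B b4-(pinacol boronate) of the pentamethyl ether | COc1cc(OC)c2c(c1)C[C@@H]1c3ccc(B4OC(C)(C)C(C)(C)O4)cc3[C@H](c3ccc(OC)c(OC)c3)Cc3cc(OC)cc-2c31
F3 | step 18 | ring B b3-phenol of the pentamethyl ether | COc1cc(OC)c2c(c1)C[C@@H]1c3cc(O)ccc3[C@H](c3ccc(OC)c(OC)c3)Cc3cc(OC)cc-2c31
F4 | step 18 | ring B b4-phenol of the pentamethyl ether | COc1cc(OC)c2c(c1)C[C@@H]1c3ccc(O)cc3[C@H](c3ccc(OC)c(OC)c3)Cc3cc(OC)cc-2c31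
F5 | step 18 | ring B b3,b4-ortho-quinone of the pentamethyl ether | COc1cc(OC)c2c(c1)C[C@@H]1C3=CC(=O)C(=O)C=C3[C@H](c3ccc(OC)c(OC)c3)Cc3cc(OC)cc-2c31
F0 | step 15 | none | none
F6 | step 12 | a4-iodo analogue of 18 | COc1cc(OC)c(I)c(C[C@H](CO[Si](C)(C)C(C)(C)C)c2ccc(OC)cc2C[C@H](CO[Si](C)(C)C(C)(C)C)c2ccc(OC)c(OC)c2)c1
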